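The route rests on cutting the dihydrofuran ring at O1–C7a and C3–C3a (benzofuran numbering), the two bonds that tie O1 and C3 to adjacent carbons of the benzene ring. This ortho pair of an ether oxygen and a carbinol carbon is read as an aryne that has taken up an alkoxide and then an aldehyde. In one operation, fluoride releases 4-acetylbenzyne and the alkoxide of an enantiopure alpha-silyloxy aldehyde; O-arylation and closure of the aryl anion onto the aldehyde build the furan ring, carry C2 over and set C3, and the new alkoxide is acetylated in the flask. The precursors are an ortho-silylaryl triflate and (R)-3-methyl-2-(triethylsilyloxy)but-3-enal. Ketone reduction, angeloylation and allylic oxidation finish the target.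

Key step: step 7

Assumption: angelic anhydride is taken as a purchasable reagent; atom numbers follow 2,3-dihydro-1-benzofuran numbering (O1, C2, C3, C3a, C4 to C7, C7a).

Step 1
Reactants: 1 1-(3-bromo-4-hydroxyphenyl)ethan-1-one
Product: 2 2-bromo-4-(2-methyl-1,3-dioxolan-2-yl)phenol
Conditions: ethylene glycol, p-TsOH (cat.), toluene, reflux, Dean–Stark
Reagents that add atoms: ethylene glycol, OCCO
Why: Acid-catalysed ketalisation with azeotropic removal of water masks the ketone against the butyllithium of step 2, and no stereocenter is formed.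

Step 2
Reactants: 2 2-bromo-4-(2-methyl-1,3-dioxolan-2-yl)phenol
Product: 5 4-(2-methyl-1,3-dioxolan-2-yl)-2-(trimethylsilyl)phenyl trifluoromethanesulfonate, via trimethylsilyl ether 3 (not isolated), via lithium phenoxide 4 (not isolated)
Conditions: (Me3Si)2NH, THF, 65 °C, then evaporation; n-BuLi, THF, −78 °C; Tf2O, −78 to 0 °C
Reagents that add atoms: hexamethyldisilazane, C[Si](C)(C)N[Si](C)(C)C; triflic anhydride, O=S(=O)(OS(=O)(=O)C(F)(F)F)C(F)(F)F
Why: O-Silylation, bromine–lithium exchange and 1,3-retro-Brook migration of silicon from oxygen to the ortho carbon give phenoxide 4, which is triflated, the standard way to an ortho-silylaryl triflate aryne precursor.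

Step 3
Reactants: 5 4-(2-methyl-1,3-dioxolan-2-yl)-2-(trimethylsilyl)phenyl trifluoromethanesulfonate
Product: 6 4-acetyl-2-(trimethylsilyl)phenyl trifluoromethanesulfonate
Conditions: 1 M HCl, acetone, rt
Reagents that add atoms: water, O
Why: Acid hydrolysis of the dioxolane returns the aryl methyl ketone, while the triflate and the aryl–silicon bond on the electron-poor ring should survive dilute acid at room temperature.

Step 4
Reactants: 7 3-methylbut-2-en-1-ol (prenol)
Product: 8 [(2S)-3,3-dimethyloxiran-2-yl]methanol
Conditions: Ti(OiPr)4 (cat.), L-(+)-diisopropyl tartrate (cat.), t-BuOOH, 4 Å molecular sieves, CH2Cl2, −20 °C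
Reagents that add atoms: tert-butyl hydroperoxide, CC(C)(C)OO
Why: Sharpless asymmetric epoxidation of a primary allylic alcohol, in which the L-(+)-tartrate titanium complex delivers oxygen to the alkene face that gives the (S)-epoxide, the same sense as for geraniol.

Step 5
Reactants: 8 [(2S)-3,3-dimethyloxiran-2-yl]methanol
Product: 10 (2R)-3-methyl-1,2-bis(triethylsilyloxy)but-3-ene, via triethylsilyl epoxy ether 9 (not isolated)
Conditions: Et3SiOTf (2.2 equiv), 2,6-lutidine, CH2Cl2, −78 °C; then DBU, −78 °C to rt
Reagents that add atoms: triethylsilyl triflate, CC[Si](CC)(CC)OS(=O)(=O)C(F)(F)F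
Why: After silylation of the hydroxyl group the silyl triflate activates the epoxide oxygen, the tertiary C–O bond opens and DBU removes a methyl proton (silyl triflate and amidine isomerisation of an epoxide to an allylic silyl ether), so the secondary C–O bond is untouched and its configuration is kept, the descriptor changing from S to R only because the priorities change.

Step 6
Reactants: 10 (2R)-3-methyl-1,2-bis(triethylsilyloxy)but-3-ene
Product: 11 (2R)-3-methyl-2-(triethylsilyloxy)but-3-enal
Conditions: (COCl)2, DMSO, CH2Cl2, −78 to −40 °C; then i-Pr2NEt, −78 °C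
Reagents that add atoms: none
Why: Under Swern conditions the less hindered primary triethylsilyl ether is cleaved and oxidised directly to the aldehyde while the secondary one stays in place (selective Swern oxidation of primary silyl ethers), and the low temperature and the hindered base should protect the alpha stereocenter and the position of the double bond.

Step 7
Reactants: 6 4-acetyl-2-(trimethylsilyl)phenyl trifluoromethanesulfonate; 11 (2R)-3-methyl-2-(triethylsilyloxy)but-3-enal
Product: 16 (2R,3S)-5-acetyl-2-(prop-1-en-2-yl)-2,3-dihydro-1-benzofuran-3-yl acetate, via 4-acetylbenzyne 12 (not isolated), via potassium alkoxide 13 (not isolated), via aryl anion 14 (not isolated), via cyclised potassium alkoxide 15 (not isolated)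
Conditions: KF, 18-crown-6, THF, 0 °C, slow addition of 6 and 11; then Ac2O, 0 °C to rt
Reagents that add atoms: acetic anhydride, CC(=O)OC(C)=O
Why: Proposed new method: fluoride removes the trimethylsilyl group of 6 to give 4-acetylbenzyne 12 and the triethylsilyl group of 11 to give alkoxide 13, whose oxygen adds to the aryne carbon para to the acetyl group; the aryl anion 14 so formed attacks the pendant aldehyde to give alkoxide 15, which acetic anhydride then traps as 16. The closest known reaction type is the aryne annulation by nucleophilic addition followed by intramolecular carbonyl trapping, shown for salicylaldehydes (to xanthenols) and for alpha-amino ketones (to 3-hydroxyindolines and indoles), but not for an aliphatic alpha-oxy aldehyde released from its silyl ether. The dihydrofuran ring closes in the 5-exo-trig mode by attack of the in-plane aryl anion on the aldehyde carbon. C2 is carried over unchanged from 11, and C3 is set in the ring closure, where the carbonyl oxygen is expected to turn away from the isopropenyl group so that the small formyl hydrogen lies next to it, which leads to the trans isomer. The step needs regioselectivity on the aryne, which rests only on the inductive pull of the acetyl group that favours the anion meta and the oxygen para to it, and it needs the alkoxide to be arylated before it enolises, which slow release at 0 °C and an aryne that is formed at the same time should secure.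

Step 8
Reactants: 16 (2R,3S)-5-acetyl-2-(prop-1-en-2-yl)-2,3-dihydro-1-benzofuran-3-yl acetate
Product: 17 (2R,3S)-5-[(1R)-1-hydroxyethyl]-2-(prop-1-en-2-yl)-2,3-dihydro-1-benzofuran-3-yl acetate
Conditions: RuCl[(R,R)-TsDPEN](p-cymene) (cat.), HCO2H/Et3N (5:2), EtOAc, rt
Reagents that add atoms: none
Why: Noyori asymmetric transfer hydrogenation of an aryl methyl ketone, in which the (R,R)-TsDPEN ligand directs hydride to the ketone face that gives the (R)-carbinol, and which leaves the alkene and the acetate alone.

Step 9
Reactants: 17 (2R,3S)-5-[(1R)-1-hydroxyethyl]-2-(prop-1-en-2-yl)-2,3-dihydro-1-benzofuran-3-yl acetate; 18 angelic anhydride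
Product: 19 (1R)-1-[(2R,3S)-3-acetoxy-2-(prop-1-en-2-yl)-2,3-dihydro-1-benzofuran-5-yl]ethyl (2Z)-2-methylbut-2-enoate
Conditions: LiN(SiMe3)2, THF, −78 °C; then 18, −78 to 0 °C
Reagents that add atoms: none
Why: O-Acylation of the lithium alkoxide by the anhydride needs no nucleophilic catalyst, so the (Z)-alkene of the angelate should not isomerise to the tiglate, and the carbinol configuration is retained because no bond to the stereocenter is broken.

Step 10
Reactants: 19 (1R)-1-[(2R,3S)-3-acetoxy-2-(prop-1-en-2-yl)-2,3-dihydro-1-benzofuran-5-yl]ethyl (2Z)-2-methylbut-2-enoate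
Product: 20 (1R)-1-[(2R,3S)-3-acetoxy-2-(3-oxoprop-1-en-2-yl)-2,3-dihydro-1-benzofuran-5-yl]ethyl (2Z)-2-methylbut-2-enoate
Conditions: SeO2, 1,4-dioxane, 70 °C
Reagents that add atoms: selenium dioxide, O=[Se]=O
Why: Riley allylic oxidation (ene reaction, then 2,3-sigmatropic shift) should take the methyl group of the isolated 1,1-disubstituted alkene to the aldehyde, the methyl group being preferred over the ring methine and the electron-poor angelate alkene reacting much more slowly, and no stereocenter is touched.

Compound list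
1 | 1-(3-bromo-4-hydroxyphenyl)ethan-1-one | CC(=O)c1ccc(O)c(Br)c1 | starting material
2 | 2-bromo-4-(2-methyl-1,3-dioxolan-2-yl)phenol | CC1(OCCO1)c1ccc(O)c(Br)c1 | intermediate
3 | [2-bromo-4-(2-methyl-1,3-dioxolan-2-yl)phenoxy]trimethylsilane | CC1(OCCO1)c1ccc(O[Si](C)(C)C)c(Br)c1 | intermediate
4 | lithium 4-(2-methyl-1,3-dioxolan-2-yl)-2-(trimethylsilyl)phenolate | CC1(OCCO1)c1ccc([O-])c([Si](C)(C)C)c1.[Li+] | intermediate
5 | 4-(2-methyl-1,3-dioxolan-2-yl)-2-(trimethylsilyl)phenyl trifluoromethanesulfonate | CC1(OCCO1)c1ccc(OS(=O)(=O)C(F)(F)F)c([Si](C)(C)C)c1 | intermediate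
6 | 4-acetyl-2-(trimethylsilyl)phenyl trifluoromethanesulfonate | CC(=O)c1ccc(OS(=O)(=O)C(F)(F)F)c([Si](C)(C)C)c1 | intermediate
7 | 3-methylbut-2-en-1-ol (prenol) | CC(C)=CCO | starting material
8 | [(2S)-3,3-dimethyloxiran-2-yl]methanol | OC[C@@H]1OC1(C)C | intermediate
9 | {[(2S)-3,3-dimethyloxiran-2-yl]methoxy}triethylsilane | CC[Si](CC)(CC)OC[C@@H]1OC1(C)C | intermediate
10 | (2R)-3-methyl-1,2-bis(triethylsilyloxy)but-3-ene | CC[Si](CC)(CC)OC[C@H](O[Si](CC)(CC)CC)C(C)=C | intermediate
11 | (2R)-3-methyl-2-(triethylsilyloxy)but-3-enal | O=C[C@H](O[Si](CC)(CC)CC)C(C)=C | intermediate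
12 | 4-acetylbenzyne [1-(3,4-didehydrophenyl)ethan-1-one] | CC(=O)C1=CC#CC=C1 | intermediate
13 | potassium (2R)-3-methyl-1-oxobut-3-en-2-olate | O=C[C@H]([O-])C(C)=C.[K+] | intermediate
14 | potassium 5-acetyl-2-{[(2R)-3-methyl-1-oxobut-3-en-2-yl]oxy}benzen-1-ide | CC(=O)c1ccc(O[C@@H](C=O)C(C)=C)[c-]c1.[K+] | intermediate
15 | potassium (2R,3S)-5-acetyl-2-(prop-1-en-2-yl)-2,3-dihydro-1-benzofuran-3-olate | C=C(C)[C@H]1Oc2ccc(C(C)=O)cc2[C@@H]1[O-].[K+] | intermediate
16 | (2R,3S)-5-acetyl-2-(prop-1-en-2-yl)-2,3-dihydro-1-benzofuran-3-yl acetate | C=C(C)[C@H]1Oc2ccc(C(C)=O)cc2[C@@H]1OC(C)=O | intermediate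
17 | (2R,3S)-5-[(1R)-1-hydroxyethyl]-2-(prop-1-en-2-yl)-2,3-dihydro-1-benzofuran-3-yl acetate | C=C(C)[C@H]1Oc2ccc([C@@H](C)O)cc2[C@@H]1OC(C)=O | intermediate
18 | angelic anhydride [(2Z)-2-methylbut-2-enoic anhydride] | C/C=C(/C)C(=O)OC(=O)/C(C)=C\C | starting material
19 | (1R)-1-[(2R,3S)-3-acetoxy-2-(prop-1-en-2-yl)-2,3-dihydro-1-benzofuran-5-yl]ethyl (2Z)-2-methylbut-2-enoate | C=C(C)[C@H]1Oc2ccc([C@@H](C)OC(=O)/C(C)=C\C)cc2[C@@H]1OC(C)=O | intermediate
20 | (1R)-1-[(2R,3S)-3-acetoxy-2-(3-oxoprop-1-en-2-yl)-2,3-dihydro-1-benzofuran-5-yl]ethyl (2Z)-2-methylbut-2-enoate | C=C(C=O)[C@H]1Oc2ccc([C@@H](C)OC(=O)/C(C)=C\C)cc2[C@@H]1OC(C)=O | target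

Total step count: 10. Longest linear sequence: 7 steps (steps 1, 2, 3, 7, 8, 9, 10; the branch through steps 4, 5, 6 is equally long).

Steps most likely to fail

1. Step 7 (Proposed new method). Several processes may go wrong.
- Regiocontrol may be lost, because the acetyl group polarises the aryne only weakly and the alkoxide may add to both aryne carbons.
- The alkoxide may enolise or condense with itself before it is arylated, with loss of enantiopurity and of material.
- The ring closure may show poor facial selectivity at C3.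
- Alkoxide 15 may be arylated by a second aryne.

The fallback uses known chemistry, makes the two bonds one after the other with their positions fixed by a fluorine and a bromine atom, sets out from 11 and comes back at 16. Purchased 1-(3-bromo-4-fluorophenyl)ethan-1-one F1 is ketalised (ethylene glycol, p-TsOH, toluene, reflux) to 2-(3-bromo-4-fluorophenyl)-2-methyl-1,3-dioxolane F2. Bromine–magnesium exchange (i-PrMgCl·LiCl, THF, −20 °C) and Felkin–Anh addition of the aryl Grignard reagent to 11 at −78 °C should form the C3–C3a bond and give the anti adduct (1S,2R)-1-[2-fluoro-5-(2-methyl-1,3-dioxolan-2-yl)phenyl]-3-methyl-2-(triethylsilyloxy)but-3-en-1-ol F3. 1 M HCl in THF removes the dioxolane and the silyl ether to give 1-{3-[(1S,2R)-1,2-dihydroxy-3-methylbut-3-en-1-yl]-4-fluorophenyl}ethan-1-one F4. K2CO3 in DMSO at 60 °C should close the O1–C7a bond by intramolecular nucleophilic aromatic substitution of the fluoride para to the acetyl group (5-exo) to give 1-[(2R,3S)-3-hydroxy-2-(prop-1-en-2-yl)-2,3-dihydro-1-benzofuran-5-yl]ethan-1-one F5. Ac2O, pyridine and DMAP (cat.) in CH2Cl2 at 0 °C then give 16.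

2. Step 10. What may go wrong: over-oxidation, competing attack at the allylic methyl groups of the angelate, and acid-promoted loss of acetic acid from C3 with aromatisation to the benzofuran at 70 °C.

The fallback sets out from 19 and comes back at 20. A Schenck ene reaction with singlet oxygen (O2, tetraphenylporphyrin, visible light, CH2Cl2, 0 °C), to which the electron-poor angelate should be inert, gives (1R)-1-[(2R,3S)-3-acetoxy-2-(3-hydroperoxyprop-1-en-2-yl)-2,3-dihydro-1-benzofuran-5-yl]ethyl (2Z)-2-methylbut-2-enoate F6. Dehydration of this primary allylic hydroperoxide with Ac2O and pyridine at 0 °C gives 20.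

3. Step 5. What may go wrong: a hydride shift in the silyl-activated epoxide that leads to the isopropyl ketone, or proton loss toward C1 in place of the methyl group.

The fallback sets out from 8 and comes back at 10. A base-mediated syn elimination with Et2Al(TMP) (TMP = 2,2,6,6-tetramethylpiperidide; toluene, 0 °C) removes a methyl proton through a cyclic transition state without a cationic intermediate and should give (2R)-3-methylbut-3-ene-1,2-diol F7. Et3SiCl and imidazole in DMF then give 10.

Further compounds
F1 | step 7 | 1-(3-bromo-4-fluorophenyl)ethan-1-one (purchased) | CC(=O)c1ccc(F)c(Br)c1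
F2 | step 7 | 2-(3-bromo-4-fluorophenyl)-2-methyl-1,3-dioxolane | CC1(OCCO1)c1ccc(F)c(Br)c1
F3 | step 7 | (1S,2R)-1-[2-fluoro-5-(2-methyl-1,3-dioxolan-2-yl)phenyl]-3-methyl-2-(triethylsilyloxy)but-3-en-1-ol | C=C(C)[C@@H](O[Si](CC)(CC)CC)[C@@H](O)c1cc(C2(C)OCCO2)ccc1F
F4 | step 7 | 1-{3-[(1S,2R)-1,2-dihydroxy-3-methylbut-3-en-1-yl]-4-fluorophenyl}ethan-1-one | C=C(C)[C@@H](O)[C@@H](O)c1cc(C(C)=O)ccc1F
F5 | step 7 | 1-[(2R,3S)-3-hydroxy-2-(prop-1-en-2-yl)-2,3-dihydro-1-benzofuran-5-yl]ethan-1-one | C=C(C)[C@H]1Oc2ccc(C(C)=O)cc2[C@@H]1O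
F6 | step 10 | (1R)-1-[(2R,3S)-3-acetoxy-2-(3-hydroperoxyprop-1-en-2-yl)-2,3-dihydro-1-benzofuran-5-yl]ethyl (2Z)-2-methylbut-2-enoate | C=C(COO)[C@H]1Oc2ccc([C@@H](C)OC(=O)/C(C)=C\C)cc2[C@@H]1OC(C)=O
F7 | step 5 | (2R)-3-methylbut-3-ene-1,2-diol | C=C(C)[C@@H](O)CO
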